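**Strategy**

Ring B, the hydroquinone ring of the depsidone (free hydroxyl para to the lactone oxygen, pyran oxygen and pyran carbon on one flank, diaryl ether oxygen on the other), is made last by ring expansion of a squarate-derived cyclobutenone. Heating a 4-hydroxy-4-(2-aryloxyvinyl)cyclobutenone that is already fused to the 2,2-dimethyl-2H-pyran opens it to a dienylketene, which closes between the ketene carbon and the aryloxy-bearing vinyl carbon: one operation builds ring B with every substituent placed and its two oxygens differentiated. The precursor carries complete ring A (ester, prenyl, chromene) on a cis enol ether oxygen; the pyran is kept at the chromene oxidation level, so no late dehydrogenation beside the prenyl group is needed.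

Key step: step 10

**Remarks on the chemistry (assumptions)**

- Compounds 15, 20, 21 and 23 are racemic (one enantiomer drawn). Their single stereocentre is destroyed within the route; the target is achiral.
- The enol ether of 21 is cis because it is made from the lithium acetylide. A trans 2-aryloxyvinyllithium would hold lithium and aryloxide antiperiplanar and should fragment to ethyne and lithium aryloxide.
- The ring B pyran is carried as the 2H-pyran from the squarate stage. A quinone oxidant applied late to a chroman would first attack the benzylic, allylic CH2 of the ring A prenyl group.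
- The ring A hydroxyl beside the ester stays free: it is hydrogen-bonded, and as lithium phenoxide it shields the ester in step 8. The lactone is closed from the acid, because transesterification of a methyl ester to an aryl lactone is uphill.

**Route**

Step 1
Reactants: 1 methyl 2,4,6-trihydroxybenzoate; 2 3-chloro-3-methylbut-1-yne
Product: 3 methyl 2,6-dihydroxy-4-[(2-methylbut-3-yn-2-yl)oxy]benzoate
Conditions: K2CO3 (1.1 equiv), KI (cat.), CuI (cat.), acetone, 56 °C
Reagents that add atoms: none
Why: Copper-catalysed O-propargylation of a phenol with a tertiary propargyl chloride should take the most acidic, non-chelated para hydroxyl, since both ortho hydroxyls are hydrogen-bonded to the ester.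

Step 2
Reactants: 4 2-methylbut-3-en-2-ol
Product: 5 tert-butyl 2-methylbut-3-en-2-yl carbonate
Conditions: n-BuLi (1.0 equiv), THF, 0 °C; Boc2O, 0 °C → rt; H2O
Reagents that add atoms: di-tert-butyl dicarbonate (Boc2O), CC(C)(C)OC(=O)OC(=O)OC(C)(C)C
Why: Acylation of the lithium alkoxide by Boc2O (carbonate formation) turns the tertiary allylic alcohol into an ionisable partner for palladium.

Step 3
Reactants: 3 methyl 2,6-dihydroxy-4-[(2-methylbut-3-yn-2-yl)oxy]benzoate; 5 tert-butyl 2-methylbut-3-en-2-yl carbonate
Product: 6 methyl 2-hydroxy-6-[(2-methylbut-3-en-2-yl)oxy]-4-[(2-methylbut-3-yn-2-yl)oxy]benzoate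
Conditions: Pd(PPh3)4 (2 mol%), THF, 0 °C → rt
Reagents that add atoms: none
Why: Tsuji–Trost O-allylation, in which the phenoxide attacks the tertiary terminus of the 1,1-dimethylallyl palladium cation to give the reverse-prenyl ether, should stop at the monoether because the second of the two equivalent hydroxyls is then locked in a hydrogen bond to the ester carbonyl.

Step 4
Reactants: 6 methyl 2-hydroxy-6-[(2-methylbut-3-en-2-yl)oxy]-4-[(2-methylbut-3-yn-2-yl)oxy]benzoate; 7 trichloroethylene
Product: 9 methyl 2-{[(E)-1,2-dichloroethenyl]oxy}-6-[(2-methylbut-3-en-2-yl)oxy]-4-[(2-methylbut-3-yn-2-yl)oxy]benzoate, via dichloroethyne 8 (not isolated)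
Conditions: K2CO3, DMF, 60 °C
Reagents that add atoms: none
Why: Vinylic substitution by elimination–addition, in which carbonate converts trichloroethylene into dichloroethyne 8 and the phenoxide adds to it in anti fashion, should give the (E)-1,2-dichlorovinyl ether at a temperature where the tertiary allyl ether does not yet rearrange.

Step 5
Reactants: 9 methyl 2-{[(E)-1,2-dichloroethenyl]oxy}-6-[(2-methylbut-3-en-2-yl)oxy]-4-[(2-methylbut-3-yn-2-yl)oxy]benzoate
Product: 11 methyl 5-{[(E)-1,2-dichloroethenyl]oxy}-7-hydroxy-2,2-dimethyl-8-(3-methylbut-2-en-1-yl)-2H-chromene-6-carboxylate, via prenyl phenol 10 (not isolated)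
Conditions: o-xylene, 95 °C, then 140 °C
Reagents that add atoms: none
Why: Two aromatic Claisen rearrangements run in temperature order: the 1,1-dimethylallyl ether shifts first to its only free ortho carbon (prenyl group, phenol 10), and the propargyl ether, one ortho carbon now blocked, then rearranges to the other and cyclises to the chromene (propargyl Claisen–cyclisation cascade), which leaves the freed hydroxyl beside the prenyl group and the dichlorovinyl ether beside the chromene.

Step 6
Reactants: 12 diisopropyl squarate; 13 2-methylbut-3-yn-2-ol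
Product: 16 3-(3-hydroxy-3-methylbut-1-yn-1-yl)-4-(propan-2-yloxy)cyclobut-3-ene-1,2-dione, via dilithium alkynide 14 (not isolated), via squarate adduct 15 (not isolated)
Conditions: n-BuLi (2.05 equiv), THF, −78 → 0 °C; 12, −78 °C; then 2 M HCl, THF, rt
Reagents that add atoms: none
Why: 1,2-Addition of a lithium acetylide to a squarate ester followed by acid-induced collapse of adduct 15 with loss of isopropanol is the standard entry to 3-alkoxy-4-alkynylcyclobutenediones, and the hindered tertiary alkoxide of 14 should not compete as a nucleophile.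

Step 7
Reactants: 16 3-(3-hydroxy-3-methylbut-1-yn-1-yl)-4-(propan-2-yloxy)cyclobut-3-ene-1,2-dione
Product: 18 3,3-dimethyl-2-oxabicyclo[4.2.0]octa-1(6),4-diene-7,8-dione, via cis-alkenyl dione 17 (not isolated)
Conditions: H2 (1 atm), Pd/CaCO3 poisoned with Pb(OAc)2 (Lindlar catalyst), quinoline, EtOAc, rt; then PPTS (cat.), CH2Cl2, rt
Reagents that add atoms: none
Why: Lindlar semi-hydrogenation should give cis alkene 17, whose tertiary hydroxyl then sits beside the isopropoxy-bearing ring carbon and displaces isopropanol by addition–elimination (vinylogous transesterification of a squarate ester), closing the 2H-pyran.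

Step 8
Reactants: 11 methyl 5-{[(E)-1,2-dichloroethenyl]oxy}-7-hydroxy-2,2-dimethyl-8-(3-methylbut-2-en-1-yl)-2H-chromene-6-carboxylate; 18 3,3-dimethyl-2-oxabicyclo[4.2.0]octa-1(6),4-diene-7,8-dione
Product: 20 methyl 7-hydroxy-5-{[(8-hydroxy-3,3-dimethyl-7-oxo-2-oxabicyclo[4.2.0]octa-1(6),4-dien-8-yl)ethynyl]oxy}-2,2-dimethyl-8-(3-methylbut-2-en-1-yl)-2H-chromene-6-carboxylate (racemic), via dilithium aryloxyacetylide 19 (not isolated)
Conditions: n-BuLi (3.1 equiv), THF, −78 → −40 °C; 18, −78 °C; AcOH, −78 °C
Reagents that add atoms: none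
Why: The dichlorovinyl ether to lithium alkynyl ether conversion (deprotonation, loss of LiCl, chlorine–lithium exchange) should give 19, whose ortho lithium phenoxide deactivates the neighbouring ester toward n-BuLi, and the acetylide should add 1,2 to the ketone of 18 next to the oxygen-bearing ring carbon because the other carbonyl is a vinylogous ester; the carbinol centre forms as a racemate and is erased in step 10.

Step 9
Reactants: 20 alkynyl carbinol
Product: 21 methyl 7-hydroxy-5-{[(Z)-2-(8-hydroxy-3,3-dimethyl-7-oxo-2-oxabicyclo[4.2.0]octa-1(6),4-dien-8-yl)ethenyl]oxy}-2,2-dimethyl-8-(3-methylbut-2-en-1-yl)-2H-chromene-6-carboxylate (racemic)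
Conditions: H2 (1 atm, 1 equiv uptake), Pd/CaCO3 poisoned with Pb(OAc)2, quinoline, EtOAc, 0 °C
Reagents that add atoms: none
Why: Lindlar semi-hydrogenation delivers hydrogen syn to the ynol ether and should give the cis enol ether, while the trisubstituted prenyl alkene, the two pyran alkenes and the tetrasubstituted cyclobutenone alkene are not reduced at one equivalent of hydrogen.

Step 10
Reactants: 21 cis enol ether cyclobutenone
Product: 24 methyl 5-[(5,8-dihydroxy-2,2-dimethyl-2H-chromen-6-yl)oxy]-7-hydroxy-2,2-dimethyl-8-(3-methylbut-2-en-1-yl)-2H-chromene-6-carboxylate, via dienylketene 22 (not isolated), via cyclohexadienone 23 (not isolated)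
Conditions: PhMe (5 mM, degassed), 110 °C, Ar, base-washed glassware
Reagents that add atoms: none
Why: Thermal conrotatory 4π opening of the cyclobutenone bond between the carbonyl carbon and the carbinol carbon gives dienylketene 22, whose ketene carbon bonds to the aryloxy-bearing vinyl carbon in a thermally allowed disrotatory 6π electrocyclisation, the only ring closure (ring B), and cyclohexadienone 23 tautomerises irreversibly to hydroquinone 24; this is the Moore rearrangement of 4-alkenyl-4-hydroxycyclobutenones. No stereocentre is created: the carbinol centre of 21 is consumed and the sp3 centre of 23 is lost on aromatisation, so the racemate converges on one achiral product. The selectivity needed is torquoselectivity, and the hydroxyl, as the stronger donor, should rotate outward, which turns the enol ether inward and cis to the ketene, while the pyran fusion holds ketene and exocyclic alkene s-cis. The cis enol ether geometry should be tolerated because the other terminus is an sp ketene carbon with no inward substituent. The ring B pattern was fixed in step 8: the carbinol carbon becomes the free-hydroxyl carbon beside the pyran oxygen, and the ketene carbon becomes the phenol between the pyran CH= carbon and the diaryl ether. Neutral, degassed, dilute conditions guard the β-hydroxy enol ether against hydrolysis before opening and the hydroquinone against oxidation afterwards.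

Step 11
Reactants: 24 hydroquinone diaryl ether methyl ester
Product: 25 5-[(5,8-dihydroxy-2,2-dimethyl-2H-chromen-6-yl)oxy]-7-hydroxy-2,2-dimethyl-8-(3-methylbut-2-en-1-yl)-2H-chromene-6-carboxylic acid
Conditions: NaSEt (6 equiv), DMF (degassed), 80 °C; then 1 M HCl, 0 °C
Reagents that add atoms: none
Why: Thiolate attack at the ester methyl group (SN2 alkyl–oxygen cleavage) should free the acid without approach to the hindered carbonyl, and the reducing, air-free medium protects the hydroquinone.

Step 12
Reactants: 25 hydroxy acid
Product: 26 Garcinisidone D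
Conditions: DCC (1.2 equiv), DMAP (cat.), CH2Cl2 (2 mM), 0 °C → rt
Reagents that add atoms: none
Why: Carbodiimide lactonisation (Steglich type, the usual depsidone closure) should form the 7-membered lactone, because only the ring B hydroxyl ortho to the diaryl ether can reach the activated carboxyl, the para hydroxyl cannot, the ring A hydroxyl is hydrogen-bonded, and high dilution suppresses intermolecular esters.

**Compound list**

1 | methyl 2,4,6-trihydroxybenzoate | COC(=O)c1c(O)cc(O)cc1O | starting material
2 | 3-chloro-3-methylbut-1-yne | CC(C)(Cl)C#C | starting material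
3 | methyl 2,6-dihydroxy-4-[(2-methylbut-3-yn-2-yl)oxy]benzoate | COC(=O)c1c(O)cc(OC(C)(C)C#C)cc1O | intermediate
4 | 2-methylbut-3-en-2-ol | CC(C)(O)C=C | starting material
5 | tert-butyl 2-methylbut-3-en-2-yl carbonate | CC(C)(C)OC(=O)OC(C)(C)C=C | intermediate
6 | methyl 2-hydroxy-6-[(2-methylbut-3-en-2-yl)oxy]-4-[(2-methylbut-3-yn-2-yl)oxy]benzoate | COC(=O)c1c(O)cc(OC(C)(C)C#C)cc1OC(C)(C)C=C | intermediate
7 | trichloroethylene | ClC=C(Cl)Cl | starting material
8 | dichloroethyne | ClC#CCl | intermediate (not isolated)
9 | methyl 2-{[(E)-1,2-dichloroethenyl]oxy}-6-[(2-methylbut-3-en-2-yl)oxy]-4-[(2-methylbut-3-yn-2-yl)oxy]benzoate | COC(=O)c1c(O/C(Cl)=C\Cl)cc(OC(C)(C)C#C)cc1OC(C)(C)C=C | intermediate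
10 | methyl 2-{[(E)-1,2-dichloroethenyl]oxy}-6-hydroxy-5-(3-methylbut-2-en-1-yl)-4-[(2-methylbut-3-yn-2-yl)oxy]benzoate | COC(=O)c1c(O/C(Cl)=C\Cl)cc(OC(C)(C)C#C)c(CC=C(C)C)c1O | intermediate (not isolated)
11 | methyl 5-{[(E)-1,2-dichloroethenyl]oxy}-7-hydroxy-2,2-dimethyl-8-(3-methylbut-2-en-1-yl)-2H-chromene-6-carboxylate | COC(=O)c1c(O)c(CC=C(C)C)c2OC(C)(C)C=Cc2c1O/C(Cl)=C\Cl | intermediate
12 | diisopropyl squarate | CC(C)OC1=C(OC(C)C)C(=O)C1=O | starting material
13 | 2-methylbut-3-yn-2-ol | CC(C)(O)C#C | starting material
14 | dilithium alkynide of 13 (lithium 4-lithio-2-methylbut-3-yn-2-olate) | [Li]C#CC(C)(C)O[Li] | intermediate (not isolated)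
15 | 4-hydroxy-4-(3-hydroxy-3-methylbut-1-yn-1-yl)-2,3-di(propan-2-yloxy)cyclobut-2-en-1-one (racemic, one enantiomer drawn) | CC(C)OC1=C(OC(C)C)[C@](O)(C#CC(C)(C)O)C1=O | intermediate (not isolated)
16 | 3-(3-hydroxy-3-methylbut-1-yn-1-yl)-4-(propan-2-yloxy)cyclobut-3-ene-1,2-dione | CC(C)OC1=C(C#CC(C)(C)O)C(=O)C1=O | intermediate
17 | 3-[(Z)-3-hydroxy-3-methylbut-1-en-1-yl]-4-(propan-2-yloxy)cyclobut-3-ene-1,2-dione | CC(C)OC1=C(/C=C\C(C)(C)O)C(=O)C1=O | intermediate (not isolated)
18 | 3,3-dimethyl-2-oxabicyclo[4.2.0]octa-1(6),4-diene-7,8-dione (2H-pyran-fused cyclobutenedione) | CC1(C)C=CC2=C(O1)C(=O)C2=O | intermediate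
19 | dilithium aryloxyacetylide from 11 (lithium phenoxide, lithium acetylide) | COC(=O)c1c(O[Li])c(CC=C(C)C)c2OC(C)(C)C=Cc2c1OC#C[Li] | intermediate (not isolated)
20 | alkynyl carbinol: 8-hydroxy-8-(aryloxyethynyl) adduct of 18 carrying ring A (racemic, one enantiomer drawn) | CC1(C)C=CC2=C(O1)[C@@](O)(C#COc1c(C(=O)OC)c(O)c(CC=C(C)C)c3OC(C)(C)C=Cc13)C2=O | intermediate
21 | key-step precursor: pyran-fused 4-hydroxy-4-[(Z)-2-(ring A aryloxy)vinyl]cyclobutenone (racemic, one enantiomer drawn) | CC1(C)C=CC2=C(O1)[C@@](O)(/C=C\Oc1c(C(=O)OC)c(O)c(CC=C(C)C)c3OC(C)(C)C=Cc13)C2=O | intermediate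
22 | dienylketene (hydroxyl outward, enol ether inward) | CC1(C)C=CC(=C=O)/C(O1)=C(/O)\C=C/Oc1c(C(=O)OC)c(O)c(CC=C(C)C)c2OC(C)(C)C=Cc12 | intermediate (not isolated)
23 | 6-aryloxy-4-hydroxycyclohexa-2,4-dienone fused to the 2H-pyran (racemic, one enantiomer drawn) | CC1(C)C=CC2=C(O1)C(O)=C[C@@H](Oc1c(C(=O)OC)c(O)c(CC=C(C)C)c3OC(C)(C)C=Cc13)C2=O | intermediate (not isolated)
24 | key-step product: methyl 5-[(5,8-dihydroxy-2,2-dimethyl-2H-chromen-6-yl)oxy]-7-hydroxy-2,2-dimethyl-8-(3-methylbut-2-en-1-yl)-2H-chromene-6-carboxylate | Oc1cc(Oc2c(C(=O)OC)c(O)c(CC=C(C)C)c3OC(C)(C)C=Cc23)c(O)c2C=CC(C)(C)Oc12 | intermediate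
25 | 5-[(5,8-dihydroxy-2,2-dimethyl-2H-chromen-6-yl)oxy]-7-hydroxy-2,2-dimethyl-8-(3-methylbut-2-en-1-yl)-2H-chromene-6-carboxylic acid | Oc1cc(Oc2c(C(=O)O)c(O)c(CC=C(C)C)c3OC(C)(C)C=Cc23)c(O)c2C=CC(C)(C)Oc12 | intermediate
26 | Garcinisidone D | CC(C)=CCc1c(O)c2c(c3c1OC(C)(C)C=C3)Oc1cc(O)c3c(c1OC2=O)C=CC(C)(C)O3 | target

**Step count**

Total: 12 steps. Longest linear sequence: 9 steps (steps 1, 3, 4, 5, 8, 9, 10, 11, 12, from 1 to 26).

**Steps most likely to fail**

Step 10. The ring opening may proceed with the hydroxyl turning inward, so that the ketene is captured by its own hydroxyl as a butenolide. The β-hydroxy enol ether may also lose its aryloxy group by trace-acid hydrolysis before it opens. The fallback sets out from 21. Both hydroxyls are silylated with N-(trimethylsilyl)imidazole (CH2Cl2, 0 °C) to the bis(trimethylsilyl) ether F1. A silyloxy group is an outward-rotating donor without an acidic proton. Heating F1 in toluene as in step 10 should give the silylated ring expansion product F2, with the silyl group retained on the former carbinol oxygen. Methanol with a trace of citric acid then removes both aryl silyl ethers, and the route is rejoined at 24.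

Step 8. Butyllithium may be consumed outside the intended sequence, or the chlorine–lithium exchange may remain incomplete. The lithium acetylide may also add to dione 18 in conjugate fashion or at the vinylogous ester carbonyl. The fallback sets out from 11. The same n-BuLi treatment is quenched with methanol, and the terminal aryl ethynyl ether F3 is isolated. F3 is deprotonated with LiN(i-Pr)2 (2.1 equiv, THF, −78 °C) to 19, now free of alkyllithium and butyl chloride. Transmetallation with anhydrous CeCl3 gives the alkynylcerium reagent F4, which is less basic and adds to conjugated ketones in the 1,2 sense. Addition of F4 to 18 returns to the route at 20.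

Step 5. The two sigmatropic shifts may occur in the wrong order: if the propargyl ether migrates before the allyl ether, the allyl group is sent on to the para position as a reverse-prenyl group. The propargyl ether may also be diverted toward the blocked ortho carbon. The fallback sets out from 3 and separates the two events. Compound 3 alone is heated (o-xylene, 140 °C); its two ortho carbons are equivalent, so only the chromene diol F5 can form. Palladium-catalysed allylation with 5, as in step 3, should take the 7-hydroxyl, which is less hindered than the 5-hydroxyl crowded by the pyran CH, and give the reverse-prenyl ether F6. Trichloroethylene and K2CO3, as in step 4 (through 8), convert the remaining hydroxyl into the dichlorovinyl ether F7. A single Claisen rearrangement at 95 °C to C-8, the only free ortho carbon, returns to the route at 11. The price is the regioselectivity of the O-allylation between two ortho hydroxyls.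

**Further compounds**

F1 | step 10 | bis(trimethylsilyl) ether of 21 (carbinol and ring A phenol silylated; racemic, one enantiomer drawn) | CC1(C)C=CC2=C(O1)[C@@](O[Si](C)(C)C)(/C=C\Oc1c(C(=O)OC)c(O[Si](C)(C)C)c(CC=C(C)C)c3OC(C)(C)C=Cc13)C2=O
F2 | step 10 | bis(trimethylsilyl) ether of 24 (ring B 8-O-silyl, ring A 7-O-silyl) | C[Si](C)(C)Oc1cc(Oc2c(C(=O)OC)c(O[Si](C)(C)C)c(CC=C(C)C)c3OC(C)(C)C=Cc23)c(O)c2C=CC(C)(C)Oc12
F3 | step 8 | methyl 5-(ethynyloxy)-7-hydroxy-2,2-dimethyl-8-(3-methylbut-2-en-1-yl)-2H-chromene-6-carboxylate | COC(=O)c1c(O)c(CC=C(C)C)c2OC(C)(C)C=Cc2c1OC#C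
F4 | step 8 | alkynylcerium dichloride derived from F3 (lithium phenoxide) | COC(=O)c1c(O[Li])c(CC=C(C)C)c2OC(C)(C)C=Cc2c1OC#C[Ce](Cl)Cl
F5 | step 5 | methyl 5,7-dihydroxy-2,2-dimethyl-2H-chromene-6-carboxylate | COC(=O)c1c(O)cc2OC(C)(C)C=Cc2c1O
F6 | step 5 | methyl 5-hydroxy-2,2-dimethyl-7-[(2-methylbut-3-en-2-yl)oxy]-2H-chromene-6-carboxylate | COC(=O)c1c(OC(C)(C)C=C)cc2OC(C)(C)C=Cc2c1O
F7 | step 5 | methyl 5-{[(E)-1,2-dichloroethenyl]oxy}-2,2-dimethyl-7-[(2-methylbut-3-en-2-yl)oxy]-2H-chromene-6-carboxylate | COC(=O)c1c(OC(C)(C)C=C)cc2OC(C)(C)C=Cc2c1O/C(Cl)=C\Cl
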